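The pitfall is to chase a rate, which falls within each run. A chain length is a quotient, so I work with the fraction of L left and carry one quantity: the ceiling, or target degree of polymerisation, which is L charged per Z charged, 55.6 in beta and 13.3 in delta. If every Z begins one chain, which is my guess, the length is the ceiling times the fraction of L gone.

| flask | L | Z | remark | time |
|---|---|---|---|---|
| amber | 0.050 M | 0.60 mM | run made earlier |  |
| green | 0.050 M | 0.45 mM | run made earlier |  |
| beta | 0.050 M | 0.90 mM |  | 12 min |
| delta | 0.012 M | 0.90 mM |  | 12 min |

| amber: time / min | amber: Q / % | green: time / min | green: Q / % |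
|---|---|---|---|
| 1.00 | 4.6 | 0.500 | 1.6 |
| 2.00 | 7.8 | 1.33 | 4.5 |
| 3.00 | 12.0 | 2.50 | 8.0 |
| 4.00 | 13.4 | 4.00 | 10.9 |

(standard deviation of a reading: 0.3 percentage points)

- which of the two ends with the longer chains by the average number of monomer units in a chain (chains begun, living or dead) ("neither" if they lie within 10%) (beta / delta / neither)
- average number of monomer units in a chain (chains begun, living or dead) at the end, beta
- average number of monomer units in a chain (chains begun, living or dead) at the end, delta

- the average divides the monomer in chains by the number of chains begun, living and dead together
- the analysis behind the earlier runs scatters by 0.3 percentage points, standard deviation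
- the earlier runs do not show the number of chains; that part of a forecast is a guess

The log-loss, minus the logarithm of the fraction left, reads 0.0471 at 1.00 min in amber and 0.144 at 4.00 min. Amber's last log-loss stands 1.25 times green's, near their Z ratio of 1.33, so I scale by Z, a factor of 1.50 for beta.

From below, beta stops dead at 4.00 min: log-loss 0.216, length 10.8. From above, amber's later pace of 0.0323 min⁻¹, slower than its opening 0.0471 min⁻¹, holds on, scaled, to 12 min: log-loss 0.603, length 25.2. Taking delta as first order in L, which no run tested, its bracket is 2.59 to 6.04, below beta's.

The forecast names beta, with 19 for beta (range 12 to 34) and 4.5 for delta (range 2 to 9), both inside my brackets: “Beta wins under either model”.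

The flask gives 16.0 for beta and 4.57 for delta, so beta ends longer, and both lengths lie inside my brackets.

    L + Z → E + Q (k = 53.0 L mol⁻¹ min⁻¹)
    2 E → J (k = 312 L mol⁻¹ min⁻¹)
    L + E → Q + E, rate k3*[E]*[L] (k = 94.8 L mol⁻¹ min⁻¹)

Delta's chains are shorter, 4.57 against 16.0 for the same flask with beta's charge of L, mainly because of its smaller charge of L. The ceilings differ by a factor of 4.17 and the lengths by 3.50, and at 12.0 min delta holds Q 34.2% against beta's 28.7%. Beta read at 50 min has Z 0% left and Q 42.0%, so its ceiling gives 23.3, and the flask there stands at 23.3.

The numbers in the tables stem from a simulated flask on assumed constants.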